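**Plan**

- The retrosynthesis cuts one skeletal bond only: the biaryl bond between C8 of the acacetin unit and C6'' of the apigenin unit (apigenin-unit locants carry double and triple primes). Both chromenone ring systems are bought intact.
- Enabling feature: each of these two ring A carbons lies between two oxygens, and O7 and O5'' stand ortho to the bond on either side. A one-carbon O7–CH2–O5'' acetal therefore holds the C8 iodide next to C6''–H and turns the coupling into closure of a seven-membered 1,3-dioxepine.
- Behind the key step the acetal is cut at O7–CH2 (8-iodo-7-hydroxy acacetin arm plus 5''-O-chloromethyl apigenin arm), then the O-protecting groups are cut.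
- Forward: acacetin arm (O7 MOM, O5 benzyl, C8 iodination, MOM off); apigenin arm (O7''/O4''' benzyl, O5'' methylthiomethyl, chloromethyl ether); Williamson union; palladium ring closure, the only ring formed and a temporary one; BCl3 then removes the bridge and the benzyl groups together.
- Stereochemistry: the target has no stereocentre, so nothing has to be set.

Key step: step 9

Remark: the target SMILES defines no axial configuration, so the C8–C6'' axis is treated as unspecified and is formed without control.

**Route**

Step 1
Reactants: 1 acacetin (5,7-dihydroxy-2-(4-methoxyphenyl)-4H-chromen-4-one); 2 chloromethyl methyl ether (MOMCl)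
Product: 3 7-O-(methoxymethyl)acacetin (5-hydroxy-7-(methoxymethoxy)-2-(4-methoxyphenyl)-4H-chromen-4-one)
Conditions: MOMCl (1.2 equiv), K2CO3, acetone, rt
Reagents that add atoms: chloromethyl methyl ether, COCCl
Why: Williamson O-alkylation in which the free, more acidic 7-hydroxyl reacts while the 5-hydroxyl stays locked in its hydrogen bond to the C4 carbonyl, so a slight excess of MOMCl should etherify O7 only.

Step 2
Reactants: 3 7-O-(methoxymethyl)acacetin; 4 benzyl bromide
Product: 5 5-O-benzyl-7-O-(methoxymethyl)acacetin (5-(benzyloxy)-7-(methoxymethoxy)-2-(4-methoxyphenyl)-4H-chromen-4-one)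
Conditions: BnBr (1.5 equiv), K2CO3, DMF, 70 °C
Reagents that add atoms: benzyl bromide, BrCc1ccccc1
Why: Williamson etherification of the chelated 5-hydroxyl, which needs a polar aprotic solvent and heat, under basic conditions that leave the MOM acetal untouched.

Step 3
Reactants: 5 5-O-benzyl-7-O-(methoxymethyl)acacetin; 6 N-iodosuccinimide
Product: 7 5-O-benzyl-8-iodo-7-O-(methoxymethyl)acacetin (5-(benzyloxy)-8-iodo-7-(methoxymethoxy)-2-(4-methoxyphenyl)-4H-chromen-4-one)
Conditions: NIS (1.1 equiv), CF3CO2H (0.2 equiv), MeCN–CH2Cl2, 0 °C to rt, dark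
Reagents that add atoms: N-iodosuccinimide, O=C1CCC(=O)N1I
Why: Electrophilic aromatic iodination, which in fully etherified 5,7-dialkoxyflavones goes to C8 (para to O5, ortho to O7 and O1, less crowded than C6 between two alkoxy groups), while ring B and C3 are deactivated by the pyranone.

Step 4
Reactants: 7 5-O-benzyl-8-iodo-7-O-(methoxymethyl)acacetin
Product: 8 5-O-benzyl-8-iodoacacetin (5-(benzyloxy)-7-hydroxy-8-iodo-2-(4-methoxyphenyl)-4H-chromen-4-one)
Conditions: HCl (1.25 M in MeOH), THF, rt to 40 °C
Reagents that add atoms: none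
Why: Acid-catalysed methanolysis (transacetalisation) of the aryl MOM acetal through the methoxymethyl oxocarbenium ion, under dilute acid that should spare the aryl benzyl ether, the aryl iodide and the flavone.

Step 5
Reactants: 9 apigenin (5,7-dihydroxy-2-(4-hydroxyphenyl)-4H-chromen-4-one); 4 benzyl bromide
Product: 10 7,4'-di-O-benzylapigenin (7-(benzyloxy)-2-[4-(benzyloxy)phenyl]-5-hydroxy-4H-chromen-4-one)
Conditions: BnBr (2.2 equiv), K2CO3, DMF, rt to 50 °C
Reagents that add atoms: benzyl bromide, BrCc1ccccc1
Why: Williamson benzylation of the two non-chelated phenols, the hydrogen-bonded 5-hydroxyl remaining free under carbonate at moderate temperature.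

Step 6
Reactants: 10 7,4'-di-O-benzylapigenin; 11 chloromethyl methyl sulfide
Product: 12 7,4'-di-O-benzyl-5-O-(methylthiomethyl)apigenin (7-(benzyloxy)-2-[4-(benzyloxy)phenyl]-5-[(methylsulfanyl)methoxy]-4H-chromen-4-one)
Conditions: NaH, ClCH2SMe, NaI (cat.), DMF, 0 °C to rt
Reagents that add atoms: chloromethyl methyl sulfide, CSCCl
Why: Williamson alkylation of the sodium 5-phenoxide (NaH breaks the chelate) by the halide activated in situ through Finkelstein exchange, the standard way to aryl methylthiomethyl ethers.

Step 7
Reactants: 12 7,4'-di-O-benzyl-5-O-(methylthiomethyl)apigenin; 13 sulfuryl chloride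
Product: 14 7,4'-di-O-benzyl-5-O-(chloromethyl)apigenin (7-(benzyloxy)-2-[4-(benzyloxy)phenyl]-5-(chloromethoxy)-4H-chromen-4-one), freed of volatiles and used crude at once
Conditions: SO2Cl2 (1.05 equiv), cyclohexene, CH2Cl2, −78 to 0 °C
Reagents that add atoms: sulfuryl chloride, O=S(=O)(Cl)Cl
Why: Sulfuryl chloride cleavage of an O,S-acetal (S-chlorination, fragmentation to the aryloxymethyl cation and MeSCl, chloride capture), with cyclohexene taking up MeSCl by addition so that the electron-rich ring A is not sulfenylated.

Step 8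
Reactants: 8 5-O-benzyl-8-iodoacacetin; 14 7,4'-di-O-benzyl-5-O-(chloromethyl)apigenin
Product: 15 mixed formaldehyde acetal joining O7 of 5-O-benzyl-8-iodoacacetin to O5'' of 7'',4'''-di-O-benzylapigenin (5-(benzyloxy)-7-[({7-(benzyloxy)-2-[4-(benzyloxy)phenyl]-4-oxo-4H-chromen-5-yl}oxy)methoxy]-8-iodo-2-(4-methoxyphenyl)-4H-chromen-4-one)
Conditions: Cs2CO3, DMF, 0 °C to rt, 14 in slight excess
Reagents that add atoms: none
Why: Williamson acetal synthesis in which the caesium 7-phenoxide of 8 (made more acidic by the ortho iodine and the para carbonyl) displaces chloride from the alpha-chloro ether, an electrophile with oxocarbenium character, to give the unsymmetrical diaryl formal.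

Step 9
Reactants: 15 mixed formaldehyde acetal
Product: 16 methylene-bridged tri-O-benzyl biflavone: a dibenzo[d,f][1,3]dioxepine in which C8 of the 5-O-benzylacacetin unit is bonded to C6'' of the 7'',4'''-di-O-benzylapigenin unit and O7 and O5'' are joined by CH2
Conditions: Pd(OAc)2 (10 mol %), PCy3·HBF4 (20 mol %), PivOH (30 mol %), K2CO3, Ag2CO3, DMA (0.02 M), 120 °C
Reagents that add atoms: none
Why: Zerovalent palladium formed from Pd(OAc)2 and PCy3 inserts into the C8–I bond, Ag2CO3 strips iodide from the arylpalladium so that pivalate can bind, pivalate-assisted concerted metalation–deprotonation breaks C6''–H, and reductive elimination from the eight-membered diarylpalladacycle forms C8–C6''. The closest known reactions are intramolecular palladium-catalysed direct arylations of tethered aryl halides that give dibenzo-fused seven-membered rings, including those across bis(aryloxy) tethers that are later removed to release 2,2'-biphenols. The one ring closed is the seven-membered 1,3-dioxepine (C7, O7, CH2, O5'', C5'', C6'', C8), and it closes in the C–C bond-forming event of an intramolecular C–H arylation. No stereocentre arises, and the twisted biaryl axis forms as a racemate. The selectivity needed is between C6'' and C8'' of the apigenin ring A, and the tether secures it: from O5'' the metal can reach only C6'', because the other carbon ortho to O5'' is the ring-fusion carbon C4a'', while the iodine fixes C8 on the acacetin ring.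

Step 10
Reactants: 16 methylene-bridged tri-O-benzyl biflavone
Product: 17 CNP0310322.0, 8-(apigenin-6-yl)acacetin (5,7-dihydroxy-8-[5,7-dihydroxy-2-(4-hydroxyphenyl)-4-oxo-4H-chromen-6-yl]-2-(4-methoxyphenyl)-4H-chromen-4-one)
Conditions: BCl3 (1 M in CH2Cl2, excess), pentamethylbenzene, CH2Cl2, −78 to 0 °C; then MeOH, rt
Reagents that add atoms: none
Why: Lewis-acid ether cleavage in which BCl3, chelated between C4''=O and O5'', opens the aryl methylene acetal (the known BCl3 cleavage of methylenedioxy arenes in the presence of methoxy groups) and, with pentamethylbenzene as a Friedel–Crafts trap for benzyl cations, removes the three aryl benzyl ethers at low temperature, while the non-chelated 4'-methyl ether should survive and methanol frees the phenols from boron.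

**Compound list**

1 | acacetin | COc1ccc(-c2cc(=O)c3c(O)cc(O)cc3o2)cc1 | starting material
2 | chloromethyl methyl ether | COCCl | starting material
3 | 7-O-(methoxymethyl)acacetin | COc1ccc(-c2cc(=O)c3c(O)cc(OCOC)cc3o2)cc1 | intermediate
4 | benzyl bromide | BrCc1ccccc1 | starting material
5 | 5-O-benzyl-7-O-(methoxymethyl)acacetin | COc1ccc(-c2cc(=O)c3c(OCc4ccccc4)cc(OCOC)cc3o2)cc1 | intermediate
6 | N-iodosuccinimide | O=C1CCC(=O)N1I | starting material
7 | 5-O-benzyl-8-iodo-7-O-(methoxymethyl)acacetin | COc1ccc(-c2cc(=O)c3c(OCc4ccccc4)cc(OCOC)c(I)c3o2)cc1 | intermediate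
8 | 5-O-benzyl-8-iodoacacetin | COc1ccc(-c2cc(=O)c3c(OCc4ccccc4)cc(O)c(I)c3o2)cc1 | intermediate
9 | apigenin | O=c1cc(-c2ccc(O)cc2)oc2cc(O)cc(O)c12 | starting material
10 | 7,4'-di-O-benzylapigenin | O=c1cc(-c2ccc(OCc3ccccc3)cc2)oc2cc(OCc3ccccc3)cc(O)c12 | intermediate
11 | chloromethyl methyl sulfide | CSCCl | starting material
12 | 7,4'-di-O-benzyl-5-O-(methylthiomethyl)apigenin | O=c1cc(-c2ccc(OCc3ccccc3)cc2)oc2cc(OCc3ccccc3)cc(OCSC)c12 | intermediate
13 | sulfuryl chloride | O=S(=O)(Cl)Cl | starting material
14 | 7,4'-di-O-benzyl-5-O-(chloromethyl)apigenin | O=c1cc(-c2ccc(OCc3ccccc3)cc2)oc2cc(OCc3ccccc3)cc(OCCl)c12 | intermediate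
15 | 8-iodo-5-O-benzylacacetin 7-O-methylene acetal with O5 of 7,4'-di-O-benzylapigenin | COc1ccc(-c2cc(=O)c3c(OCc4ccccc4)cc(OCOc5cc(OCc6ccccc6)cc6oc(-c7ccc(OCc8ccccc8)cc7)cc(=O)c56)c(I)c3o2)cc1 | intermediate
16 | methylene-bridged tri-O-benzyl biflavone (dibenzo[d,f][1,3]dioxepine) | COc1ccc(-c2cc(=O)c3c(OCc4ccccc4)cc4OCOc5c(-c4c3o2)c(OCc3ccccc3)cc3oc(-c4ccc(OCc6ccccc6)cc4)cc(=O)c35)cc1 | intermediate
17 | CNP0310322.0, 8-(apigenin-6-yl)acacetin | COc1ccc(-c2cc(=O)c3c(O)cc(O)c(-c4c(O)cc5oc(-c6ccc(O)cc6)cc(=O)c5c4O)c3o2)cc1 | target

**Step count**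

Total: 10 steps. Longest linear sequence: 7 steps (steps 1, 2, 3, 4, 8, 9, 10 from acacetin).

**Steps most likely to fail**

Step 9. The hindered, electron-rich arylpalladium species may be reduced (protodeiodination) faster than it cleaves the doubly flanked C6''–H bond, so the tetra-ortho-substituted axis would not form. The fallback couples two carbon–iodine bonds reductively across the same tether. It sets out from 10: iodination ortho to the chelated hydroxyl (I2, TlOAc, CH2Cl2) should give 7,4'-di-O-benzyl-6-iodoapigenin F1. The operations of steps 6 to 8 repeated on F1 (NaH and ClCH2SMe; SO2Cl2 with cyclohexene; Cs2CO3 with 8) should lead through the 5-O-methylthiomethyl ether of 7,4'-di-O-benzyl-6-iodoapigenin F2 and the 5-O-chloromethyl ether of 7,4'-di-O-benzyl-6-iodoapigenin F3 to the 8,6''-diiodo mixed formaldehyde acetal F4. Intramolecular Ullmann coupling of F4 (Cu powder, DMF, 130–150 °C) then closes the dioxepine, and the route is rejoined at 16.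

Step 10. The Lewis acid may also remove the 4'-methyl group, the opened bridge may alkylate a phloroglucinol-type ring carbon as an aryloxymethyl cation, or the diaryl acetal may outlast the conditions. The fallback separates the two tasks and avoids benzyl cations. It sets out from 16: hydrogenolysis (H2, Pd/C, THF–MeOH) should give the methylene-bridged biflavone triphenol F5. Transacetalisation of F5 with ethane-1,2-dithiol and BF3·OEt2 (CH2Cl2–MeNO2, rt) then carries the bridge carbon off as 1,3-dithiolane and arrives at 17.

Step 7. SO2Cl2 or MeSCl may chlorinate or sulfenylate the electron-rich apigenin ring A, or the chloromethyl ether held next to the C4'' carbonyl may ionise and hydrolyse before it meets the phenoxide. The fallback puts the one-carbon unit on the other oxygen and uses no electrophilic sulfur or chlorine reagent. It sets out from 8: alkylation of its caesium phenoxide with a large excess of bromochloromethane (Cs2CO3, BrCH2Cl–DMF, rt) should give the 7-O-chloromethyl ether of 5-O-benzyl-8-iodoacacetin F6. Addition of F6 to the sodium 5-phenoxide of 10 (NaH, DMF, 0 °C) should give 15, where the route is rejoined without 12 and 14.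

**Further compounds**

F1 | step 9 | 7,4'-di-O-benzyl-6-iodoapigenin | O=c1cc(-c2ccc(OCc3ccccc3)cc2)oc2cc(OCc3ccccc3)c(I)c(O)c12
F2 | step 9 | 5-O-methylthiomethyl ether of 7,4'-di-O-benzyl-6-iodoapigenin | O=c1cc(-c2ccc(OCc3ccccc3)cc2)oc2cc(OCc3ccccc3)c(I)c(OCSC)c12
F3 | step 9 | 5-O-chloromethyl ether of 7,4'-di-O-benzyl-6-iodoapigenin | O=c1cc(-c2ccc(OCc3ccccc3)cc2)oc2cc(OCc3ccccc3)c(I)c(OCCl)c12
F4 | step 9 | 8,6''-diiodo mixed formaldehyde acetal | COc1ccc(-c2cc(=O)c3c(OCc4ccccc4)cc(OCOc5c(I)c(OCc6ccccc6)cc6oc(-c7ccc(OCc8ccccc8)cc7)cc(=O)c56)c(I)c3o2)cc1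
F5 | step 10 | methylene-bridged biflavone triphenol | COc1ccc(-c2cc(=O)c3c(O)cc4OCOc5c(-c4c3o2)c(O)cc3oc(-c4ccc(O)cc4)cc(=O)c35)cc1
F6 | step 7 | 7-O-chloromethyl ether of 5-O-benzyl-8-iodoacacetin | COc1ccc(-c2cc(=O)c3c(OCc4ccccc4)cc(OCCl)c(I)c3o2)cc1
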